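**Plan**
- Retrosynthesis: ring D is cut at C10a–C6b and C7–C8 (pyrone–alkyne [4+2], then loss of CO2). Then follow O11–C11a (Mitsunobu, inversion), O5–C6 (Mitsunobu), C11a–C6a (allenylzinc plus ring A aldehyde) and the two bonds of ring E (prenyl cation annulation).
- Enabling feature: ring D is fused to ring C through C6b/C10a, carries O11 on C10a and has the methoxy carbon C9 para to C6b. A 3-oxy-5-bromo-2-pyrone tethered through O11–C11a–C6a to an ethynyl group on C6a maps exactly onto this.
- Forward order: ring E onto ring A; C11a–C6a with both stereocentres; ring B; the bromopyronyl ether; rings C and D together; then bromide to methoxy and detosylation.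
- Stereochemistry: C6a comes from an (R)-propargylic mesylate made by Noyori transfer hydrogenation. C11a is set by the anti-selective allenylzinc addition and then inverted in the pyronyl Mitsunobu step to give the cis ether. The key step creates no stereocentre.
- The ring A phenol is masked as a tosylate: it forces the regiochemistry of ring E, survives fluoride and damps ionisation at C11a.

Key step: step 15

Remark: pterocarpan numbering is used (ring A C1–C4a/C11b, O5, C6, C6a, ring D C6b–C10a, O11, C11a); the target is the (6aS,11aS) cis isomer, and the allenylzinc addition of step 8 is assumed to follow its usual anti-SN2′/syn-SE2′ course.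

**Route**

Step 1
Reactants: 1 2,4,6-trihydroxybenzaldehyde
Product: 2 4-formyl-3,5-dihydroxyphenyl 4-methylbenzenesulfonate
Conditions: TsCl (1.0 equiv), K2CO3 (1.0 equiv), acetone, 0 °C → rt
Reagents that add atoms: 4-toluenesulfonyl chloride, Cc1ccc(cc1)S(=O)(=O)Cl
Why: Regioselective phenol O-sulfonylation; the 4-hydroxyl is the most acidic and the only one not chelated to the formyl group, so one equivalent of sulfonyl chloride should react there.

Step 2
Reactants: 2 4-formyl-3,5-dihydroxyphenyl 4-methylbenzenesulfonate; 3 2-methylbut-3-en-2-ol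
Product: 5 8-formyl-7-hydroxy-2,2-dimethylchroman-5-yl 4-methylbenzenesulfonate, via C-prenylated phenol 4 (not isolated)
Conditions: BF3·OEt2 (0.5 equiv), 1,4-dioxane, 25 → 50 °C
Reagents that add atoms: none
Why: Friedel–Crafts C-prenylation at the position ortho/para to the two free hydroxyls, then acid-catalysed Markovnikov hydroalkoxylation of the prenyl olefin by the only adjacent free phenol (the other neighbour is the tosylate), should give the chroman with its ring oxygen next to the formyl-bearing carbon.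

Step 3
Reactants: 5 8-formyl-7-hydroxy-2,2-dimethylchroman-5-yl 4-methylbenzenesulfonate
Product: 6 7-[(tert-butyldimethylsilyl)oxy]-8-formyl-2,2-dimethylchroman-5-yl 4-methylbenzenesulfonate
Conditions: TBSCl, imidazole, DMF, rt
Reagents that add atoms: tert-butyldimethylsilyl chloride, CC(C)(C)[Si](C)(C)Cl
Why: Standard phenol silylation; it prevents formation of a zinc phenoxide chelate that would deactivate the aldehyde in step 8, and the group falls off with the other silyl groups in step 9.

Step 4
Reactants: 7 (tert-butyldimethylsilyloxy)acetaldehyde; 8 ethynyltrimethylsilane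
Product: 10 rac-1-[(tert-butyldimethylsilyl)oxy]-4-(trimethylsilyl)but-3-yn-2-ol, via lithium acetylide 9 (not isolated)
Conditions: n-BuLi, THF, −78 °C; then 7; aq NH4Cl
Reagents that add atoms: none
Why: 1,2-Addition of a lithium acetylide to an aldehyde.

Step 5
Reactants: 10 rac-1-[(tert-butyldimethylsilyl)oxy]-4-(trimethylsilyl)but-3-yn-2-ol
Product: 11 1-[(tert-butyldimethylsilyl)oxy]-4-(trimethylsilyl)but-3-yn-2-one
Conditions: activated MnO2 (excess), CH2Cl2, rt
Reagents that add atoms: none
Why: MnO2 oxidation of a propargylic alcohol to the ynone; the silyl cap keeps the ynone stable.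

Step 6
Reactants: 11 1-[(tert-butyldimethylsilyl)oxy]-4-(trimethylsilyl)but-3-yn-2-one
Product: 12 (R)-1-[(tert-butyldimethylsilyl)oxy]-4-(trimethylsilyl)but-3-yn-2-ol
Conditions: RuCl[(S,S)-TsDPEN](p-cymene) (1 mol %), i-PrOH, rt
Reagents that add atoms: none
Why: Noyori asymmetric transfer hydrogenation of an alkynyl ketone; the (S,S) catalyst distinguishes the alkynyl from the sp3 substituent as it does aryl from methyl, and the carbinol is R here only because CH2OSi outranks the alkynyl carbon.

Step 7
Reactants: 12 (R)-1-[(tert-butyldimethylsilyl)oxy]-4-(trimethylsilyl)but-3-yn-2-ol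
Product: 13 (R)-1-[(tert-butyldimethylsilyl)oxy]-4-(trimethylsilyl)but-3-yn-2-yl methanesulfonate
Conditions: MsCl, Et3N, CH2Cl2, −78 → 0 °C
Reagents that add atoms: methanesulfonyl chloride, CS(=O)(=O)Cl
Why: O-Sulfonylation with retention at the carbinol carbon.

Step 8
Reactants: 6 7-[(tert-butyldimethylsilyl)oxy]-8-formyl-2,2-dimethylchroman-5-yl 4-methylbenzenesulfonate; 13 (R)-1-[(tert-butyldimethylsilyl)oxy]-4-(trimethylsilyl)but-3-yn-2-yl methanesulfonate
Product: 15 7-[(tert-butyldimethylsilyl)oxy]-8-[(1R,2S)-2-{[(tert-butyldimethylsilyl)oxy]methyl}-1-hydroxy-4-(trimethylsilyl)but-3-yn-1-yl]-2,2-dimethylchroman-5-yl 4-methylbenzenesulfonate, via allenylzinc 14 (not isolated)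
Conditions: 13 (1.5 equiv), Pd(OAc)2 (5 mol %), PPh3 (5 mol %), Et2Zn (3 equiv), THF, −78 → −20 °C; aq NH4Cl
Reagents that add atoms: none
Why: Palladium/zinc-mediated propargylation of an aldehyde: zerovalent palladium displaces the mesylate anti-SN2′, ethyl–zinc exchange gives the (aR)-allenylzinc 14, and its SE2′ addition through a cyclic transition state is anti-selective, so C6a (S) comes from the mesylate with net inversion and C11a (R) from the anti preference.

Step 9
Reactants: 15 7-[(tert-butyldimethylsilyl)oxy]-8-[(1R,2S)-2-{[(tert-butyldimethylsilyl)oxy]methyl}-1-hydroxy-4-(trimethylsilyl)but-3-yn-1-yl]-2,2-dimethylchroman-5-yl 4-methylbenzenesulfonate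
Product: 16 8-[(1R,2S)-2-ethynyl-1,3-dihydroxypropyl]-7-hydroxy-2,2-dimethylchroman-5-yl 4-methylbenzenesulfonate
Conditions: Bu4NF (4 equiv), THF, 0 °C → rt; aqueous work-up
Reagents that add atoms: none
Why: Fluoride cleaves the aryl silyl ether, the primary silyl ether and the alkynylsilane in one operation, while the aryl tosylate is inert to fluoride at room temperature.

Step 10
Reactants: 16 8-[(1R,2S)-2-ethynyl-1,3-dihydroxypropyl]-7-hydroxy-2,2-dimethylchroman-5-yl 4-methylbenzenesulfonate
Product: 17 (9S,10R)-9-ethynyl-10-hydroxy-2,2-dimethyl-3,4,9,10-tetrahydro-2H,8H-pyrano[2,3-f]chromen-5-yl 4-methylbenzenesulfonate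
Conditions: PPh3, DIAD, THF (0.01 M), 0 °C
Reagents that add atoms: none
Why: Intramolecular Mitsunobu etherification: the betaine activates the unhindered primary alcohol and the phenol closes ring B (6-exo-tet), as in known cyclisations of 1-(2-hydroxyaryl)propane-1,3-diols to chroman-4-ols; neither stereocentre is touched, so the anti adduct becomes the trans 3-ethynylchroman-4-ol.

Step 11
Reactants: 18 3-hydroxy-2H-pyran-2-one
Product: 19 2-oxo-2H-pyran-3-yl acetate
Conditions: Ac2O, pyridine, CH2Cl2, 0 °C → rt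
Reagents that add atoms: acetic anhydride, CC(=O)OC(C)=O
Why: Enol acetylation; masking the enol removes its directing effect towards C4 before bromination.

Step 12
Reactants: 19 2-oxo-2H-pyran-3-yl acetate
Product: 21 5-bromo-2-oxo-2H-pyran-3-yl acetate, via trans-5,6-dibromide 20 (not isolated)
Conditions: Br2 (1.05 equiv), CH2Cl2, 0 °C → rt; then Et3N, 0 °C
Reagents that add atoms: bromine, BrBr
Why: Bromine addition–dehydrobromination of a 2-pyrone; with C3 blocked and the enol acylated, the electrophile should attack C5, the position activated by the ring oxygen, just as 3-bromo-2-pyrone is brominated to 3,5-dibromo-2-pyrone.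

Step 13
Reactants: 21 5-bromo-2-oxo-2H-pyran-3-yl acetate
Product: 22 5-bromo-3-hydroxy-2H-pyran-2-one
Conditions: HCl (1.25 M in MeOH, 0.2 equiv), MeOH, rt
Reagents that add atoms: none
Why: Acid-catalysed transesterification of the enol acetate; 2-pyrones tolerate acidic methanol (coumalic acid is esterified under such conditions).

Step 14
Reactants: 17 (9S,10R)-9-ethynyl-10-hydroxy-2,2-dimethyl-3,4,9,10-tetrahydro-2H,8H-pyrano[2,3-f]chromen-5-yl 4-methylbenzenesulfonate; 22 5-bromo-3-hydroxy-2H-pyran-2-one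
Product: 23 (9S,10S)-10-[(5-bromo-2-oxo-2H-pyran-3-yl)oxy]-9-ethynyl-2,2-dimethyl-3,4,9,10-tetrahydro-2H,8H-pyrano[2,3-f]chromen-5-yl 4-methylbenzenesulfonate
Conditions: 22 (1.3 equiv), PPh3, DIAD, toluene/THF, −20 → 0 °C
Reagents that add atoms: none
Why: Mitsunobu etherification with the acidic enolic hydroxyl of the pyrone as pronucleophile; SN2 inversion at C11a converts the trans alcohol into the cis ether, the neighbouring ethynyl group is small, and the para tosyloxy group plus the non-polar medium should disfavour ionisation of the oxyphosphonium intermediate.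

Step 15
Reactants: 23 (9S,10S)-10-[(5-bromo-2-oxo-2H-pyran-3-yl)oxy]-9-ethynyl-2,2-dimethyl-3,4,9,10-tetrahydro-2H,8H-pyrano[2,3-f]chromen-5-yl 4-methylbenzenesulfonate
Product: 25 (6aS,11aS)-9-bromo-3-(tosyloxy)pterocarpan fused at C1–C2 to the 2,2-dimethyldihydropyran ring E (ring oxygen on C1), via bridged lactone 24 (not isolated)
Conditions: PhCl (0.01 M), 2,6-di-tert-butyl-4-methylpyridine (0.2 equiv), 130 °C, sealed tube
Reagents that add atoms: none
Why: On heating, the pyrone diene (C3=C4–C5=C6) of 23 should add across the tethered ethynyl group in an intramolecular [4+2] cycloaddition, forming C10a–C6b and C8–C7 and giving the 2-oxabicyclo[2.2.2]octadienone 24. Retro-[4+2] loss of CO2 from 24 is irreversible at this temperature and delivers the benzene ring D directly; the closest known reaction type is the intramolecular Diels–Alder reaction of alkyne-tethered 2-pyrones with CO2 extrusion, with bromo-2-pyrones known as especially reactive dienes. Ring C closes as a five-membered ring through the three-atom tether O11–C11a–C6a (diene terminus to internal alkyne carbon), and ring D closes by the cycloaddition–cycloreversion pair. No stereocentre is formed; C6a and C11a are carried through, and only the cis arrangement of O11 and the ethynyl group on ring B lets the reacting termini meet. The tether fixes the regiochemistry, placing bromine at C9 para to C6b. The selectivity needed is cycloaddition over heterolysis of the benzylic C11a–O bond, which the para tosyloxy group, the non-polar solvent and the hindered base should secure.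

Step 16
Reactants: 25 (6aS,11aS)-9-bromo-3-(tosyloxy)pterocarpan fused at C1–C2 to the 2,2-dimethyldihydropyran ring E
Product: 26 (6aS,11aS)-9-methoxy-3-(tosyloxy)pterocarpan fused at C1–C2 to the 2,2-dimethyldihydropyran ring E
Conditions: Pd2(dba)3 (1 mol %), tBuBrettPhos (2.4 mol %), NaOtBu (1.4 equiv), MeOH (5 equiv), 1,4-dioxane, 50 °C
Reagents that add atoms: methanol, CO
Why: Palladium-catalysed C–O cross-coupling of an aryl bromide with methanol under mild conditions; the aryl bromide should undergo oxidative addition far faster than the aryl tosylate, and no ring A phenoxide is exposed to hot base.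

Step 17
Reactants: 26 (6aS,11aS)-9-methoxy-3-(tosyloxy)pterocarpan fused at C1–C2 to the 2,2-dimethyldihydropyran ring E
Product: 27 (6aS,11aS)-3-hydroxy-9-methoxypterocarpan fused at C1–C2 to the 2,2-dimethyldihydropyran ring E (CNP0207547.1)
Conditions: Mg turnings (excess), MeOH, rt, ultrasound; aq NH4Cl
Reagents that add atoms: none
Why: Reductive S–O cleavage of an aryl tosylate by magnesium in methanol (electron transfer) at room temperature should free the phenol without hot base, which could open ring C through a para-quinone methide.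

**Compound list**
1 | 2,4,6-trihydroxybenzaldehyde | O=Cc1c(O)cc(O)cc1O | starting material
2 | 4-formyl-3,5-dihydroxyphenyl 4-methylbenzenesulfonate | O=Cc1c(O)cc(OS(=O)(=O)c2ccc(C)cc2)cc1O | intermediate
3 | 2-methylbut-3-en-2-ol | CC(C)(O)C=C | starting material
4 | 4-formyl-3,5-dihydroxy-2-(3-methylbut-2-en-1-yl)phenyl 4-methylbenzenesulfonate | O=Cc1c(O)cc(OS(=O)(=O)c2ccc(C)cc2)c(CC=C(C)C)c1O | intermediate
5 | 8-formyl-7-hydroxy-2,2-dimethylchroman-5-yl 4-methylbenzenesulfonate | O=Cc1c(O)cc(OS(=O)(=O)c3ccc(C)cc3)c2CCC(C)(C)Oc12 | intermediate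
6 | 7-[(tert-butyldimethylsilyl)oxy]-8-formyl-2,2-dimethylchroman-5-yl 4-methylbenzenesulfonate | O=Cc1c(O[Si](C)(C)C(C)(C)C)cc(OS(=O)(=O)c3ccc(C)cc3)c2CCC(C)(C)Oc12 | intermediate
7 | (tert-butyldimethylsilyloxy)acetaldehyde | CC(C)(C)[Si](C)(C)OCC=O | starting material
8 | ethynyltrimethylsilane | C#C[Si](C)(C)C | starting material
9 | lithium (trimethylsilyl)acetylide | [Li]C#C[Si](C)(C)C | intermediate
10 | rac-1-[(tert-butyldimethylsilyl)oxy]-4-(trimethylsilyl)but-3-yn-2-ol | CC(C)(C)[Si](C)(C)OCC(O)C#C[Si](C)(C)C | intermediate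
11 | 1-[(tert-butyldimethylsilyl)oxy]-4-(trimethylsilyl)but-3-yn-2-one | CC(C)(C)[Si](C)(C)OCC(=O)C#C[Si](C)(C)C | intermediate
12 | (R)-1-[(tert-butyldimethylsilyl)oxy]-4-(trimethylsilyl)but-3-yn-2-ol | CC(C)(C)[Si](C)(C)OC[C@H](O)C#C[Si](C)(C)C | intermediate
13 | (R)-1-[(tert-butyldimethylsilyl)oxy]-4-(trimethylsilyl)but-3-yn-2-yl methanesulfonate | CC(C)(C)[Si](C)(C)OC[C@H](OS(C)(=O)=O)C#C[Si](C)(C)C | intermediate
14 | (aR)-ethyl[4-(tert-butyldimethylsilyloxy)-1-(trimethylsilyl)buta-1,2-dien-1-yl]zinc | CC[Zn]C([Si](C)(C)C)=[C@]=C([H])CO[Si](C)(C)C(C)(C)C | intermediate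
15 | 7-[(tert-butyldimethylsilyl)oxy]-8-[(1R,2S)-2-{[(tert-butyldimethylsilyl)oxy]methyl}-1-hydroxy-4-(trimethylsilyl)but-3-yn-1-yl]-2,2-dimethylchroman-5-yl 4-methylbenzenesulfonate | O[C@@H](c1c(O[Si](C)(C)C(C)(C)C)cc(OS(=O)(=O)c3ccc(C)cc3)c2CCC(C)(C)Oc12)[C@H](CO[Si](C)(C)C(C)(C)C)C#C[Si](C)(C)C | intermediate
16 | 8-[(1R,2S)-2-ethynyl-1,3-dihydroxypropyl]-7-hydroxy-2,2-dimethylchroman-5-yl 4-methylbenzenesulfonate | O[C@@H](c1c(O)cc(OS(=O)(=O)c3ccc(C)cc3)c2CCC(C)(C)Oc12)[C@H](CO)C#C | intermediate
17 | (9S,10R)-9-ethynyl-10-hydroxy-2,2-dimethyl-3,4,9,10-tetrahydro-2H,8H-pyrano[2,3-f]chromen-5-yl 4-methylbenzenesulfonate (trans 3-ethynylchroman-4-ol of rings A, B, E) | O[C@H]1c3c(cc(OS(=O)(=O)c5ccc(C)cc5)c4c3OC(C)(C)CC4)OC[C@@H]1C#C | intermediate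
18 | 3-hydroxy-2H-pyran-2-one | O=C1OC=CC=C1O | starting material
19 | 2-oxo-2H-pyran-3-yl acetate | CC(=O)OC1=CC=COC1=O | intermediate
20 | trans-5,6-dibromo-2-oxo-5,6-dihydro-2H-pyran-3-yl acetate (racemic, one enantiomer drawn) | CC(=O)OC1=C[C@H](Br)[C@@H](Br)OC1=O | intermediate
21 | 5-bromo-2-oxo-2H-pyran-3-yl acetate | CC(=O)OC1=CC(Br)=COC1=O | intermediate
22 | 5-bromo-3-hydroxy-2H-pyran-2-one | O=C1OC=C(Br)C=C1O | intermediate
23 | (9S,10S)-10-[(5-bromo-2-oxo-2H-pyran-3-yl)oxy]-9-ethynyl-2,2-dimethyl-3,4,9,10-tetrahydro-2H,8H-pyrano[2,3-f]chromen-5-yl 4-methylbenzenesulfonate (cis ether) | O=C2OC=C(Br)C=C2O[C@@H]1c3c(cc(OS(=O)(=O)c5ccc(C)cc5)c4c3OC(C)(C)CC4)OC[C@@H]1C#C | intermediate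
24 | bridged cycloadduct of 23: 2-oxabicyclo[2.2.2]octa-5,7-dien-3-one in which C10a and C8 are bridged by C(=O)–O (one of the two bridge epimers drawn; both lose CO2 to 25) | O=C1O[C@H]2C=C3[C@H]4COc5cc(OS(=O)(=O)c6ccc(C)cc6)c6CCC(C)(C)Oc6c5[C@H]4O[C@]31C=C2Br | intermediate
25 | (6aS,11aS)-9-bromo-3-(tosyloxy)pterocarpan with the 2,2-dimethyl-3,4-dihydro-2H-pyran ring E fused at C1–C2 (ring oxygen on C1) | Brc1ccc2c(c1)O[C@@H]1c3c(cc(OS(=O)(=O)c5ccc(C)cc5)c4c3OC(C)(C)CC4)OC[C@H]21 | intermediate
26 | (6aS,11aS)-9-methoxy-3-(tosyloxy)pterocarpan with ring E fused at C1–C2 | COc1ccc2c(c1)O[C@@H]1c3c(cc(OS(=O)(=O)c5ccc(C)cc5)c4c3OC(C)(C)CC4)OC[C@H]21 | intermediate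
27 | (6aS,11aS)-3-hydroxy-9-methoxypterocarpan with ring E fused at C1–C2 (CNP0207547.1) | COc1ccc2c(c1)O[C@@H]1c3c(cc(O)c4c3OC(C)(C)CC4)OC[C@H]21 | target

**Step count**
Total: 17 steps. Longest linear sequence: 11 steps (steps 4–10, then 14–17).

**Steps most likely to fail, with fallbacks**

Step 15. Heterolysis of the benzylic C11a–O bond (loss of the pyronol, elimination to a 2H-chromene) may outrun a slow cycloaddition to the unactivated alkyne. The fallback lowers the oxidation level of the dienophile and sets out from 17. Semi-hydrogenation (H2, Pd/CaCO3 poisoned with Pb(OAc)2, quinoline) would give the trans 3-vinylchroman-4-ol F1. Mitsunobu reaction of F1 with 22 would give the cis pyronyl ether F2. A terminal alkene should add to the bromopyrone at about 80–100 °C to give the bridged lactone F3, in which O11 is no longer bound to a leaving group. Stronger heating would then expel CO2 to give the 6b,7-dihydro arene F4, and dehydrogenation (DDQ, 0 °C) would return to the route at 25.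

Step 14. Ionisation of the oxyphosphonium intermediate at the electron-rich, ring-held benzylic carbon may cause loss of configuration at C11a or elimination instead of clean inversion. The fallback forms the C11a–O11 bond before ring B exists and sets out from 15, where only the secondary hydroxyl is free and the doubly ortho-substituted aryl group is twisted out of the plane a benzylic cation needs. Mitsunobu reaction of 15 with 22 would give the open-chain (1S,2S) pyronyl ether F5. Buffered fluoride (Bu4NF/AcOH, THF, 0 °C) would remove the three silyl groups to give the phenol–alcohol F6, and the ring B Mitsunobu closure (PPh3, DIAD) would come back to the route at 23.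

Step 12. Bromination may occur at C4 or C6, or bromine may add across the enol acetate double bond, instead of substituting at C5. The fallback brings the halogen in with the pyrone and introduces the oxygen afterwards. It does not branch from a compound of the route but replaces 18–21 by commercial coumalic acid F7. Bromodecarboxylation (NBS, LiOAc, MeCN/H2O) is known to give 3,5-dibromo-2H-pyran-2-one F8. Palladium-catalysed couplings of F8 are known to take place at C3, so Miyaura borylation (B2pin2, KOAc, Pd(dppf)Cl2, 1,4-dioxane, 80 °C) should give the 3-boronate F9. Oxidation (NaBO3·4H2O, THF/H2O) would return to the route at 22.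

**Further compounds**
F1 | step 15 | (9S,10R)-9-ethenyl-10-hydroxy-2,2-dimethyl-3,4,9,10-tetrahydro-2H,8H-pyrano[2,3-f]chromen-5-yl 4-methylbenzenesulfonate | O[C@H]1c3c(cc(OS(=O)(=O)c5ccc(C)cc5)c4c3OC(C)(C)CC4)OC[C@@H]1C=C
F2 | step 15 | (9S,10S)-10-[(5-bromo-2-oxo-2H-pyran-3-yl)oxy]-9-ethenyl-2,2-dimethyl-3,4,9,10-tetrahydro-2H,8H-pyrano[2,3-f]chromen-5-yl 4-methylbenzenesulfonate | O=C2OC=C(Br)C=C2O[C@@H]1c3c(cc(OS(=O)(=O)c5ccc(C)cc5)c4c3OC(C)(C)CC4)OC[C@@H]1C=C
F3 | step 15 | bridged lactone from the pyrone–alkene cycloaddition of F2 (C10a and C8 bridged by C(=O)–O, C6b and C7 saturated; the new centres form as a mixture and are left undefined) | O=C1OC2CC3[C@H]4COc5cc(OS(=O)(=O)c6ccc(C)cc6)c6CCC(C)(C)Oc6c5[C@H]4OC31C=C2Br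
F4 | step 15 | (6aS,11aS)-9-bromo-6b,7-dihydro-3-(tosyloxy)pterocarpan with ring E fused at C1–C2 (C6b epimers) | BrC1=CCC2C(=C1)O[C@@H]1c3c(cc(OS(=O)(=O)c5ccc(C)cc5)c4c3OC(C)(C)CC4)OC[C@H]21
F5 | step 14 | 8-[(1S,2S)-1-[(5-bromo-2-oxo-2H-pyran-3-yl)oxy]-2-{[(tert-butyldimethylsilyl)oxy]methyl}-4-(trimethylsilyl)but-3-yn-1-yl]-7-[(tert-butyldimethylsilyl)oxy]-2,2-dimethylchroman-5-yl 4-methylbenzenesulfonate | O=C1OC=C(Br)C=C1O[C@H](c2c(O[Si](C)(C)C(C)(C)C)cc(OS(=O)(=O)c4ccc(C)cc4)c3CCC(C)(C)Oc23)[C@H](CO[Si](C)(C)C(C)(C)C)C#C[Si](C)(C)C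
F6 | step 14 | 8-[(1S,2S)-1-[(5-bromo-2-oxo-2H-pyran-3-yl)oxy]-2-(hydroxymethyl)but-3-yn-1-yl]-7-hydroxy-2,2-dimethylchroman-5-yl 4-methylbenzenesulfonate | O=C1OC=C(Br)C=C1O[C@H](c2c(O)cc(OS(=O)(=O)c4ccc(C)cc4)c3CCC(C)(C)Oc23)[C@H](CO)C#C
F7 | step 12 | coumalic acid (2-oxo-2H-pyran-5-carboxylic acid) | O=C(O)C1=COC(=O)C=C1
F8 | step 12 | 3,5-dibromo-2H-pyran-2-one | O=C1OC=C(Br)C=C1Br
F9 | step 12 | 5-bromo-3-(4,4,5,5-tetramethyl-1,3,2-dioxaborolan-2-yl)-2H-pyran-2-one | CC1(C)OB(OC1(C)C)C1=CC(Br)=COC1=O
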